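## Structural features

The target is a 3,4-dihydro-2H-chromene: a benzene ring fused to a dihydropyran ring. It carries a free phenol at C5, a methyl group at C2 and, at C4, a 4,5-dimethoxynaphthalen-1-yl group joined through a C(sp3)–C(sp2) bond to naphthalene C1'. The two stereocentres, C2 (R) and C4 (S), are separated by the C3 methylene, and the methyl and naphthyl groups lie on opposite faces of the pyran ring (2,4-trans). C4 is a diarylmethine wedged between the two ortho oxygens of the resorcinol ring (O1 on C8a, the hydroxyl on C5) and the peri region of the naphthalene, so C4–C4a is the most congested bond in the molecule. The fragile parts are the very electron-rich peri-dimethoxynaphthalene (easily oxidised, open to electrophiles), the free phenol and the doubly benzylic C4–H. The real difficulty is to make the crowded C4–C4a bond with control of C4 and then to place C2 trans to it. Hydride delivery to a cyclic C2 oxocarbenium ion would be expected to come anti to the C4 aryl group and give the cis isomer, so C2 has to be set by a reagent and closed with inversion. The key step uses the fact that C4 is a naphthylic carbon flanked by C3 and C4a: an acetyl radical that adds to the CH2 terminus of a 1-vinylnaphthalene (C2–C3) leaves a stabilised radical exactly at C4, where a nickel-bound aryl group from resorcinol C2 can be attached (C4–C4a).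

## Logic of the disconnections

13 to 12: the O1–C2 ether bond is cut. An SN2 closure by a phenol oxygen transfers a carbinol configuration into the ring with inversion, so the cyclic stereocentre becomes an acyclic one that a reagent can set. The gain is an open chain whose two phenols are equivalent. The demand is a clean intramolecular displacement at a secondary carbon without elimination, starting from the S carbinol.

12 to 11: no skeletal bond is cut; the two phenolic O–H bonds are masked as acetals. This is needed because free phenols would not survive the lithiation and the coupling, and the acetals direct the metalation. The demand is an acid cleavage that spares the electron-rich rings and the carbinol.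

11 to 10: the C2–H bond is removed, carbinol to ketone. A methyl ketone is exactly what an acetyl radical delivers, and the change leaves C4 as the only stereocentre. The demand is a reduction that distinguishes a methyl from a methylene flank under reagent control.

10 to 4, 8 and 9: the C2–C3 and C4–C4a bonds are cut, both at the two carbons of a vinyl group. This gives three simple pieces and builds the whole carbon chain of the pyran ring and the diarylmethine in one operation. The demands are terminal addition of the acyl radical, aryl transfer from a doubly ortho-substituted iodide, and enantiocontrol at C4 by the ligand on nickel.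

8 to 6 to 5: the C–I bond (through 7) and the two O–CH2 bonds are cut. The position between the two oxygens is the one uniquely activated for lithiation, so the regiochemistry of the resorcinol unit is fixed before the coupling. The demand is selective deprotonation at that carbon.

4 to 3 to 1: the C=C bond and then the C1'–CHO bond are cut. The carbon para to a methoxy group of 1 is its most nucleophilic free position, and the symmetry of 1 makes both such carbons equivalent. The demand is mono-formylation at that site.

## Other disconnections considered

Alternative 1: The cut is made inside the naphthalene, at C1'–C8a' and C4'–C4a', so that the oxygenated ring carrying the chroman is assembled last. In the forward direction the iodo triflate A1 is treated with an alkyllithium; halogen–lithium exchange and loss of triflate release 3-methoxybenzyne A2, which is trapped in a [4+2] cycloaddition by the chroman-substituted vinylketene silyl acetal A3. The adduct should aromatise by loss of its alkoxy group to the naphthol A4, which still needs O-methylation and hydrogenolysis of the benzyl ether.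
- In its favour: the methoxy group of A2 polarises the aryne, so the nucleophilic diene terminus (the carbon bearing the chroman) should bond to the aryne carbon remote from it, placing the new oxygen peri to the methoxy group as required. The crowded C4–C1' bond is not made by a coupling at all; it is already present in A3.
- Against it here: the step creates no stereocentre, so C2 and C4 must both be installed earlier in a multi-step synthesis of A3. The C4–H of A3 is allylic to the diene and must survive strong base. The regiochemical preference of a 3-alkoxyaryne is usually good but seldom complete. The differentiated naphthalene oxygens are of no use for a target with two methyl ethers and cost two finishing steps.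
- Comparison: structurally it is linear where the chosen plan is convergent. Mechanistically, a pericyclic trapping with predictable orientation is the equal or the better of a radical–nickel relay onto a doubly ortho-substituted aryl iodide, as far as certainty of the bond-forming event goes. It contributes nothing to stereocontrol and is clearly longer.

Alternative 2: The cut removes C4–C4a and O1–C2 and traces the resorcinol ring back to cyclohexane-1,3-dione A6 and the C2–C3–C4 unit to the naphthyl enal A5 (one Wittig step from 3). In the forward direction a diarylprolinol silyl ether condenses with A5 to an iminium ion, C2 of A6 adds to the β-carbon from the open face, and the enol oxygen closes onto the aldehyde to give the lactol A7.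
- In its favour: this Michael–hemiacetalisation is among the best-established organocatalytic enantioselective C–C bond formations and needs neither metal nor protecting groups. The dione reacts unambiguously at the carbon between its carbonyls, which settles the resorcinol C2 regiochemistry without lithiation. On the setting of C4 it is the equal or the better of the chosen plan, because the precedent is closer and the C4–C4a bond is made to an unhindered sp2 carbon.
- Against it here: C2 arrives as a lactol carbon without its methyl group, which must be added by a methyl nucleophile to an oxocarbenium ion with substrate control of the trans relationship. The enone ring must be dehydrogenated to the phenol late, beside an easily oxidised peri-dimethoxynaphthalene and a C4–H activated towards the same oxidants; over-oxidation to a chromene is the obvious hazard.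
- Comparison: structurally both plans build the pyran from a three-carbon unit between the naphthyl carbon and a 1,3-dioxygenated six-membered ring. Mechanistically the alternative replaces an uncertain hindered coupling by a secure polar addition but moves the uncertainty to the late oxidation and to C2. In step count it is about equal, perhaps one step shorter on paper, and it is better in freedom from protecting groups. The chosen plan keeps the ring aromatic throughout and sets C2 by a reagent.

Alternative 3: The cut removes C3–C4 and O1–C2, a formal [4+2] between an ortho-quinone methide and an enol ether. In the forward direction a chiral phosphoric acid dehydrates the triol A8 (obtainable by adding 7 to 3 and removing the acetals) to the ortho-quinone methide A9. A9 takes up ethyl vinyl ether A10 across C4 and O1 within the chiral ion pair to give the cis acetal A11. Exchange of ethoxy for methyl through the C2 oxocarbenium ion, with the methyl nucleophile entering anti to the C4 naphthyl group, would then give the trans target.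
- In its favour: the pyran ring and C4 are made in one step from a precursor two steps away from building blocks the chosen plan also uses. The C4–C4a bond comes from a simple carbonyl addition instead of a hindered cross-coupling. In step economy this alternative is the better of the two (about six steps against eight), and on the construction of the crowded C4–C4a bond it is also the better.
- Against it here: the cation from A8 is stabilised so strongly by the 4-methoxynaphthyl group and the two ortho oxygens that an uncatalysed, achiral pathway may compete. The geometry of A9 with a bulky 1-naphthyl group is not secured. The methyl-for-ethoxy exchange must be run next to a free phenol, and its trans selectivity rests on the conformation of the oxocarbenium ion and not on a reagent.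
- Comparison: structurally both are convergent unions of the same two aromatic halves. Mechanistically the alternative is polar and metal-free where the chosen plan is a radical–organometallic relay. In stereocontrol the chosen plan has the advantage at C2 (a reagent-controlled carbinol transferred with inversion), while the alternative has the shorter access to C4.

Key step: step 5

Remark on numbering: chroman numbering (O1, C2, C3, C4, C4a, C8a) is used for the chain atoms also in the open-chain intermediates; primed numbers refer to the naphthalene.

Assumption: the sense of induction of the nickel ligand in step 5 cannot be predicted with confidence for this substrate. The antipode that gives the 4S ketone is to be found in a first screening run (both antipodes are available from valinol), and the route is written for that antipode.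

Step 1
Reactants: 1 1,8-dimethoxynaphthalene
Product: 3 4,5-dimethoxynaphthalene-1-carbaldehyde, via iminium dichlorophosphate 2 (not isolated)
Conditions: POCl3 (1.5 equiv), DMF, 0 °C then 70 °C; aq. NaOAc, rt
Reagents that add atoms: N,N-dimethylformamide, CN(C)C=O; water, O
Why: Vilsmeier–Haack formylation: the chloroiminium electrophile attacks C4, para to a methoxy group and the most nucleophilic unhindered position, and the iminium salt 2 is hydrolysed to the aldehyde on buffered work-up; the symmetry of 1 makes the two para positions equivalent, so one monoaldehyde is expected.

Step 2
Reactants: 3 4,5-dimethoxynaphthalene-1-carbaldehyde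
Product: 4 1-ethenyl-4,5-dimethoxynaphthalene
Conditions: Ph3PCH3Br, KOt-Bu, THF, 0 °C to rt
Reagents that add atoms: methyltriphenylphosphonium bromide, C[P+](c1ccccc1)(c1ccccc1)c1ccccc1.[Br-]
Why: Wittig methylenation of a non-enolisable aromatic aldehyde with the unstabilised ylide; no stereochemistry arises, and the electron-rich vinylarene is stored cold with a trace of BHT until use.

Step 3
Reactants: 5 resorcinol (benzene-1,3-diol)
Product: 6 1,3-bis(methoxymethoxy)benzene
Conditions: MOMCl (2.5 equiv), i-Pr2NEt, CH2Cl2, 0 °C to rt
Reagents that add atoms: chloromethyl methyl ether, COCCl
Why: Double O-alkylation of the phenol (Williamson-type acetal formation); the methoxymethyl ethers are the smallest removable groups that direct the coming lithiation and withstand butyllithium, the radical coupling and borane.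

Step 4
Reactants: 6 1,3-bis(methoxymethoxy)benzene
Product: 8 2-iodo-1,3-bis(methoxymethoxy)benzene, via aryllithium 7 (not isolated)
Conditions: n-BuLi, THF, 0 °C; then I2, −78 °C to rt
Reagents that add atoms: iodine, II
Why: Directed ortho-metalation: the C2 hydrogen lies between two coordinating acetal oxygens and is removed selectively to give 7, which is then iodinated by iodine.

Step 5
Reactants: 4 1-ethenyl-4,5-dimethoxynaphthalene, 8 2-iodo-1,3-bis(methoxymethoxy)benzene, 9 pyruvic acid (2-oxopropanoic acid)
Product: 10 (4S)-4-[2,6-bis(methoxymethoxy)phenyl]-4-(4,5-dimethoxynaphthalen-1-yl)butan-2-one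
Conditions: 8 (1.0 equiv), 4 (1.5 equiv), 9 (2.0 equiv), 4CzIPN (2 mol %), NiBr2·glyme (10 mol %), i-Pr-BiOX (antipode giving 4S, 12 mol %), Cs2CO3, degassed DMA, blue LEDs (450 nm), 25 °C
Reagents that add atoms: none
Why: Photoexcited 4CzIPN oxidises caesium pyruvate formed from 9, and loss of CO2 leaves the nucleophilic acetyl radical, which adds to the unsubstituted vinyl carbon of 4 (bond C2–C3) because only this mode places the new radical at C4, where it is delocalised into the naphthalene. Zerovalent nickel bound to the chiral bis(oxazoline) inserts into the C–I bond of 8, the divalent arylnickel takes up the C4 radical, and reductive elimination from trivalent nickel forms C4–C4a, after which the monovalent nickel halide is reduced by the photocatalyst radical anion and both cycles close (radical capture by zerovalent nickel ahead of oxidative addition would reach the same trivalent intermediate). The closest known reaction type is the nickel–photoredox three-component acyl-arylation of alkenes with α-oxo acids and aryl halides, taken together with the enantioselective alkyl-arylation of vinylarenes under chiral bis(oxazoline) or biimidazoline nickel catalysts. No ring is closed. The one new stereocentre, C4, is controlled by the ligand on nickel: capture of a stabilised naphthylic radical is expected to be reversible, so the configuration is decided in the reductive elimination inside the chiral pocket, and the ligand antipode is chosen for 4S. The step needs terminal regioselectivity in the radical addition (secured by the naphthylic stabilisation), alkene addition ahead of direct acyl–aryl coupling (favoured by an excess of 4 over the small stationary amount of arylnickel) and aryl transfer from a doubly ortho-substituted iodide (helped by the weak C–I bond and the small, flexible acetal groups). The acetals, the aryl methyl ethers and the product ketone should be inert to the weakly basic conditions at room temperature.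

Step 6
Reactants: 10 (4S)-4-[2,6-bis(methoxymethoxy)phenyl]-4-(4,5-dimethoxynaphthalen-1-yl)butan-2-one
Product: 11 (2S,4S)-4-[2,6-bis(methoxymethoxy)phenyl]-4-(4,5-dimethoxynaphthalen-1-yl)butan-2-ol
Conditions: (R)-Me-CBS (20 mol %), BH3·SMe2, THF, −20 °C; MeOH quench, aq. work-up
Reagents that add atoms: none
Why: Corey–Bakshi–Shibata reduction: the (R)-oxazaborolidine binds borane at nitrogen and the ketone at boron through the lone pair on the side of the smaller methyl flank, so hydride goes to the face that gives the 2S carbinol; the stereocentre is under reagent control, the remote C4 centre should bias it little, and any 2R epimer is a diastereomer removable by chromatography.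

Step 7
Reactants: 11 (2S,4S)-4-[2,6-bis(methoxymethoxy)phenyl]-4-(4,5-dimethoxynaphthalen-1-yl)butan-2-ol
Product: 12 2-[(1S,3S)-1-(4,5-dimethoxynaphthalen-1-yl)-3-hydroxybutyl]benzene-1,3-diol
Conditions: conc. HCl (cat.), MeOH (dilute), 45 °C
Reagents that add atoms: none
Why: Acid-catalysed cleavage of the two methoxymethyl acetals by acetal exchange with methanol, which traps the methoxymethyl cation as dimethoxymethane; the carbinol is not benzylic and C4–H is not acidic, so neither stereocentre should be touched, and the aryl methyl ethers are stable to dilute HCl.

Step 8
Reactants: 12 2-[(1S,3S)-1-(4,5-dimethoxynaphthalen-1-yl)-3-hydroxybutyl]benzene-1,3-diol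
Product: 13 (2R,4S)-4-(4,5-dimethoxynaphthalen-1-yl)-2-methyl-3,4-dihydro-2H-chromen-5-ol (cladonaphchrom A)
Conditions: PPh3, DIAD, THF (high dilution), 0 °C to rt
Reagents that add atoms: none
Why: Intramolecular Mitsunobu etherification: the carbinol is activated as the alkoxyphosphonium ion and displaced by a phenoxide oxygen in a 6-exo-tet SN2 closure with inversion, turning the S carbinol into the 2R ring centre and giving the 2,4-trans chroman with C4 untouched; the two phenols are interchanged by rotation about the C4–aryl bond, so either gives the same product and the other remains as the C5 hydroxyl.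

## Compound list

1 | 1,8-dimethoxynaphthalene | COc1cccc2cccc(OC)c12 | starting material
2 | [(4,5-dimethoxynaphthalen-1-yl)methylidene]dimethylazanium dichlorophosphate | COc1cccc2c(C=[N+](C)C)ccc(OC)c12.[O-]P(=O)(Cl)Cl | intermediate
3 | 4,5-dimethoxynaphthalene-1-carbaldehyde | COc1cccc2c(C=O)ccc(OC)c12 | intermediate
4 | 1-ethenyl-4,5-dimethoxynaphthalene | COc1cccc2c(C=C)ccc(OC)c12 | intermediate
5 | resorcinol (benzene-1,3-diol) | Oc1cccc(O)c1 | starting material
6 | 1,3-bis(methoxymethoxy)benzene | COCOc1cccc(OCOC)c1 | intermediate
7 | [2,6-bis(methoxymethoxy)phenyl]lithium | COCOc1cccc(OCOC)c1[Li] | intermediate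
8 | 2-iodo-1,3-bis(methoxymethoxy)benzene | COCOc1cccc(OCOC)c1I | intermediate
9 | pyruvic acid (2-oxopropanoic acid) | CC(=O)C(=O)O | starting material
10 | (4S)-4-[2,6-bis(methoxymethoxy)phenyl]-4-(4,5-dimethoxynaphthalen-1-yl)butan-2-one | COc1cccc2c([C@H](CC(C)=O)c3c(OCOC)cccc3OCOC)ccc(OC)c12 | intermediate
11 | (2S,4S)-4-[2,6-bis(methoxymethoxy)phenyl]-4-(4,5-dimethoxynaphthalen-1-yl)butan-2-ol | COc1cccc2c([C@H](C[C@H](C)O)c3c(OCOC)cccc3OCOC)ccc(OC)c12 | intermediate
12 | 2-[(1S,3S)-1-(4,5-dimethoxynaphthalen-1-yl)-3-hydroxybutyl]benzene-1,3-diol | COc1cccc2c([C@H](C[C@H](C)O)c3c(O)cccc3O)ccc(OC)c12 | intermediate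
13 | (2R,4S)-4-(4,5-dimethoxynaphthalen-1-yl)-2-methyl-3,4-dihydro-2H-chromen-5-ol (cladonaphchrom A) | COc1cccc2c([C@@H]3C[C@@H](C)Oc4cccc(O)c43)ccc(OC)c12 | target

## Step count and uncertain steps

Total: 8 steps. Longest linear sequence: 6 steps (steps 1, 2, 5, 6, 7, 8 from 1; the branch from 5 through steps 3, 4, 5, 6, 7, 8 is equally long).

**Step 5 (key step).** The most likely failure is slow radical capture and reductive elimination at an arylnickel whose two ortho substituents shield the metal. The acetyl and naphthylic radicals would then be diverted into direct acyl–aryl coupling, hydroacylation or dimerisation of the alkene, and reduction of the aryl iodide. Photo-oxidation or triplet sensitisation of the electron-rich vinylnaphthalene can also consume 4, and a congested reductive elimination may give weak enantio-induction.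

Fallback, setting out from 7 (made from 6) and from 1 and returning at 10: 7 is quenched with DMF to give 2,6-bis(methoxymethoxy)benzaldehyde F1. Claisen–Schmidt condensation of F1 with acetone (aq. NaOH) gives (E)-4-[2,6-bis(methoxymethoxy)phenyl]but-3-en-2-one F2. Separately, 1 is brominated with NBS in MeCN to 1-bromo-4,5-dimethoxynaphthalene F3. Bromine–lithium exchange with n-BuLi, B(Oi-Pr)3 and mild hydrolysis give (4,5-dimethoxynaphthalen-1-yl)boronic acid F4. A Hayashi–Miyaura conjugate addition of F4 to F2, catalysed by Rh(acac)(C2H4)2 and the BINAP antipode that gives 4S (dioxane–water, 60–90 °C), forms the same C4 stereocentre and delivers 10. The electron-rich naphthylboronic acid is used as the nucleophile because a 2,6-dialkoxyphenylboronic acid would be expected to protodeboronate.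

**Step 6.** The likely failure is incomplete facial discrimination, because the ketone is flanked by a methyl and a methylene group and the selectivity for such ketones is lower than for aryl ketones.

Fallback, setting out from 10 and returning at 11: 10 is reduced with NaBH4 in MeOH to 11 together with its C2 epimer, (2R,4S)-4-[2,6-bis(methoxymethoxy)phenyl]-4-(4,5-dimethoxynaphthalen-1-yl)butan-2-ol F5, and the two diastereomers are separated by chromatography. F5 is inverted by a Mitsunobu reaction with 4-nitrobenzoic acid (PPh3, DIAD, THF) to (2S,4S)-4-[2,6-bis(methoxymethoxy)phenyl]-4-(4,5-dimethoxynaphthalen-1-yl)butan-2-yl 4-nitrobenzoate F6. Methanolysis (K2CO3, MeOH) returns 11, so the whole of 10 can be carried forward.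

**Step 7.** The likely failure is electrophilic attack of the released methoxymethyl cation (a formaldehyde equivalent) on the freed resorcinol ring or on the naphthalene during acid cleavage, leading to hydroxymethylation or methylene bridging.

Fallback, setting out from 5 and returning at 12, with benzyl ethers removed under neutral conditions: 5 is iodinated with I2 and NaHCO3 in water to 2-iodobenzene-1,3-diol F7. Benzylation (BnBr, K2CO3, DMF) gives 1,3-bis(benzyloxy)-2-iodobenzene F8. The three-component coupling of F8 with 4 and 9 under the conditions of step 5 gives (4S)-4-[2,6-bis(benzyloxy)phenyl]-4-(4,5-dimethoxynaphthalen-1-yl)butan-2-one F9. Corey–Bakshi–Shibata reduction as in step 6 gives (2S,4S)-4-[2,6-bis(benzyloxy)phenyl]-4-(4,5-dimethoxynaphthalen-1-yl)butan-2-ol F10. Hydrogenolysis (H2, Pd/C, EtOAc–MeOH) gives 12. The larger benzyl groups make the coupling somewhat more demanding, which is why this is the reserve.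

**Step 8.** The likely failure is elimination of the activated secondary alcohol, or intermolecular etherification, competing with ring closure by a hindered phenol.

Fallback, setting out from 11 and returning at 13, which replaces the redox condensation by a base-mediated displacement: 11 is mesylated (MsCl, Et3N, CH2Cl2, 0 °C) to (2S,4S)-4-[2,6-bis(methoxymethoxy)phenyl]-4-(4,5-dimethoxynaphthalen-1-yl)butan-2-yl methanesulfonate F11. The acetals are cleaved (HCl, MeOH) to (2S,4S)-4-(2,6-dihydroxyphenyl)-4-(4,5-dimethoxynaphthalen-1-yl)butan-2-yl methanesulfonate F12. K2CO3 in DMF at rt then closes the ring by phenoxide SN2 displacement with inversion to give 13.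

## Further compounds

F1 | step 5 | 2,6-bis(methoxymethoxy)benzaldehyde | COCOc1cccc(OCOC)c1C=O
F2 | step 5 | (E)-4-[2,6-bis(methoxymethoxy)phenyl]but-3-en-2-one | COCOc1cccc(OCOC)c1/C=C/C(C)=O
F3 | step 5 | 1-bromo-4,5-dimethoxynaphthalene | COc1cccc2c(Br)ccc(OC)c12
F4 | step 5 | (4,5-dimethoxynaphthalen-1-yl)boronic acid | COc1cccc2c(B(O)O)ccc(OC)c12
F5 | step 6 | (2R,4S)-4-[2,6-bis(methoxymethoxy)phenyl]-4-(4,5-dimethoxynaphthalen-1-yl)butan-2-ol | COc1cccc2c([C@H](C[C@@H](C)O)c3c(OCOC)cccc3OCOC)ccc(OC)c12
F6 | step 6 | (2S,4S)-4-[2,6-bis(methoxymethoxy)phenyl]-4-(4,5-dimethoxynaphthalen-1-yl)butan-2-yl 4-nitrobenzoate | COc1cccc2c([C@H](C[C@H](C)OC(=O)c3ccc(cc3)[N+](=O)[O-])c3c(OCOC)cccc3OCOC)ccc(OC)c12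
F7 | step 7 | 2-iodobenzene-1,3-diol | Oc1cccc(O)c1I
F8 | step 7 | 1,3-bis(benzyloxy)-2-iodobenzene | Ic1c(OCc2ccccc2)cccc1OCc1ccccc1
F9 | step 7 | (4S)-4-[2,6-bis(benzyloxy)phenyl]-4-(4,5-dimethoxynaphthalen-1-yl)butan-2-one | COc1cccc2c([C@H](CC(C)=O)c3c(OCc4ccccc4)cccc3OCc3ccccc3)ccc(OC)c12
F10 | step 7 | (2S,4S)-4-[2,6-bis(benzyloxy)phenyl]-4-(4,5-dimethoxynaphthalen-1-yl)butan-2-ol | COc1cccc2c([C@H](C[C@H](C)O)c3c(OCc4ccccc4)cccc3OCc3ccccc3)ccc(OC)c12
F11 | step 8 | (2S,4S)-4-[2,6-bis(methoxymethoxy)phenyl]-4-(4,5-dimethoxynaphthalen-1-yl)butan-2-yl methanesulfonate | COc1cccc2c([C@H](C[C@H](C)OS(C)(=O)=O)c3c(OCOC)cccc3OCOC)ccc(OC)c12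
F12 | step 8 | (2S,4S)-4-(2,6-dihydroxyphenyl)-4-(4,5-dimethoxynaphthalen-1-yl)butan-2-yl methanesulfonate | COc1cccc2c([C@H](C[C@H](C)OS(C)(=O)=O)c3c(O)cccc3O)ccc(OC)c12
A1 | alternative 1 | 2-iodo-3-methoxyphenyl trifluoromethanesulfonate | COc1cccc(OS(=O)(=O)C(F)(F)F)c1I
A2 | alternative 1 | 3-methoxybenzyne (1-methoxy-2,3-didehydrobenzene) | COC1=CC=CC#C1
A3 | alternative 1 | tert-butyl({(3E)-4-[(2R,4S)-5-(benzyloxy)-2-methyl-3,4-dihydro-2H-chromen-4-yl]-1-methoxybuta-1,3-dien-1-yl}oxy)dimethylsilane | COC(O[Si](C)(C)C(C)(C)C)=C/C=C/[C@@H]1C[C@@H](C)Oc2cccc(OCc3ccccc3)c21
A4 | alternative 1 | 4-[(2R,4S)-5-(benzyloxy)-2-methyl-3,4-dihydro-2H-chromen-4-yl]-8-methoxynaphthalen-1-ol | Oc1ccc([C@@H]3C[C@@H](C)Oc4cccc(OCc5ccccc5)c43)c2cccc(OC)c12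
A5 | alternative 2 | (2E)-3-(4,5-dimethoxynaphthalen-1-yl)prop-2-enal | COc1cccc2c(/C=C/C=O)ccc(OC)c12
A6 | alternative 2 | cyclohexane-1,3-dione | O=C1CCCC(=O)C1
A7 | alternative 2 | (4S)-4-(4,5-dimethoxynaphthalen-1-yl)-2-hydroxy-2,3,4,6,7,8-hexahydro-5H-chromen-5-one | COc1cccc2c([C@@H]3CC(O)OC4=C3C(=O)CCC4)ccc(OC)c12
A8 | alternative 3 | 2-[(4,5-dimethoxynaphthalen-1-yl)(hydroxy)methyl]benzene-1,3-diol | COc1cccc2c(C(O)c3c(O)cccc3O)ccc(OC)c12
A9 | alternative 3 | 6-[(4,5-dimethoxynaphthalen-1-yl)methylidene]-5-hydroxycyclohexa-2,4-dien-1-one | COc1cccc2c(C=C3C(=O)C=CC=C3O)ccc(OC)c12
A10 | alternative 3 | ethoxyethene (ethyl vinyl ether) | C=COCC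
A11 | alternative 3 | (2R,4S)-4-(4,5-dimethoxynaphthalen-1-yl)-2-ethoxy-3,4-dihydro-2H-chromen-5-ol | COc1cccc2c([C@@H]3C[C@H](OCC)Oc4cccc(O)c43)ccc(OC)c12
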